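The pitfall here was to carry the plateau of the closed flask straight over to the tank and the fed run, where part of the substrate has had little time when it is read.

| flask | substrate | free catalyst | remark | time |
|---|---|---|---|---|
| noon | 0.14 M | 0.28 mM | run made earlier |  |
| autumn | 0.070 M | 0.28 mM | run made earlier |  |
| dawn | 0.11 M | 0.28 mM | run made earlier |  |
| dusk | 0.14 M | 0.56 mM | run made earlier |  |
| west | 0.14 M | 0.28 mM | a single well-mixed tank run continuously and read at steady state, 30 min in it on average |  |
| north-west | 0.14 M | 0.28 mM | a closed flask charged with all of it at once and left for 30 min | 30 min |
| east | 0.14 M (fed, over 30.0 min) | 0.28 mM | all but substrate at the start; substrate goes in evenly over 30.0 min, the run ends at 30 min | 30 min |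

- noon (time / min: target / %): 1.50: 39.1; 5.00: 54.2; 8.00: 54.3; 12.0: 54.9; 20.0: 54.7
- autumn (time / min: target / %): 4.00: 52.6; 8.00: 55.2; 10.0: 54.1; 15.0: 54.9; 20.0: 55.3
- dawn (time / min: target / %): 1.33: 37.2; 2.50: 47.9; 5.00: 54.4; 10.0: 56.0; 20.0: 55.2
- dusk (time / min: target / %): 1.33: 33.3; 2.50: 42.3; 5.00: 49.2; 10.0: 53.0; 20.0: 53.8

(each reading ± 0.5 percentage points)

- the set-up with the highest amount of target at the outlet or at the end, in percent of the substrate put in ("none" if the first two lie within 2 percentage points) (west / north-west / east / none)
- amount of target at the outlet or at the end, in percent of the substrate put in, west
- amount of target at the outlet or at the end, in percent of the substrate put in, north-west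
- amount of target at the outlet or at the end, in percent of the substrate put in, east

- the stated concentrations are those of everything mixed, before any reaction; amounts are the same in each set-up
- the feed brings no volume worth counting
- the earlier runs were made in a closed, stirred flask

The last readings of the noon, autumn and dawn runs averaged 55.1%, with substrate from 0.070 M to 0.14 M, so I took that as the plateau. I then followed one molecule. The first dawn reading, 37.2% after 1.33 min, gave 1.18 min for the lag, the mean time a molecule of substrate takes to reach its share of the plateau in a pseudo-first-order approach. One reading is thin, but the noon run gave 1.21 min, nearly the same.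

In the tank, a molecule reaches its share before leaving with chance 30 min over 30 min plus the lag, so I reckoned 53.0%. In the fed run, the average molecule falls short by the lag over the dosing time, which gave 52.9%. For the north-west flask I expected the plateau.

My objection was that this gap of 2.1 percentage points barely clears the margin of 2 points. The tank reaches that margin at a lag of 1.13 min, just 0.0500 min below mine, and the scatter of one reading moves the lag by 0.0294 min. Worse, in the dusk run the lag read 1.38 min at 1.33 min but 2.03 min at 5.00 min, so the dusk readings did not look like a single exponential. I leaned to north-west without confidence.

The forecast gave 52.9% for west, 55% for north-west and 52.8% for east, against my 53.0%, 55.1% and 52.9%, and chose north-west: “The flask wins, but only by about 2 points, so the margin is marginal.”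

The simulation gave 53.6% for west, 54.9% for north-west and 54.1% for east, so the answer was none, the first two lying 0.80 points apart, less than the margin. The north-west flask ended with 17.7% substrate, less than the 21.3% at the west tank's outlet.

    free catalyst ⇌ dormant form (K = 0.520, k = 2.80 × 10⁻⁴ s⁻¹)
    target + free catalyst ⇌ isomer of the product + free catalyst, rate k2*[free catalyst]*[target] forward; the back reaction follows from the equilibrium constant (K = 0.500, k = 0.760 M⁻¹ s⁻¹)
    2 free catalyst → spent catalyst (k = 0.490 M⁻¹ s⁻¹)
    isomer of the product + free catalyst ⇌ substrate + free catalyst, rate k4*[free catalyst]*[isomer of the product] forward; the back reaction follows from the equilibrium constant (k = 9.50 M⁻¹ s⁻¹)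
    substrate ⇌ target (K = 3.10, k = 0.00760 s⁻¹)

Put backwards through the same reckoning, the tank's shortfall is worth a lag of 0.677 min and the east flask's 0.420 min, both shorter than the 1.18 min read from the dawn run.

The earlier runs and the new flask come from a simulation from invented constants, and the scatter is random.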